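**Strategy.** Ring A (the isochromene carrying the acetoxypropenyl chain; C7, S) and ring B (primed; C7′ R, C6′ R) hold the same C6–C7(Me)(O)–C8 array in opposite absolute sense, and C6′ is a reduced C6. The two carbocycles are therefore the two enantiomers of one 7-aroyloxy-7-methyl-1H-isochromene-6,8-dione. That monomer is built racemic, with no asymmetric step. One Ru-catalysed transfer hydrogenation at C6 then resolves it: the (R)-enantiomer becomes the cis-(6R,7R)-hydroxy ester (ring B after a 1,2-aroyl shift), the (S)-enantiomer is left as ring A. Both enantiomers are consumed, and the halves are rejoined at C5 by a vinylogous Knoevenagel condensation.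

Key step: step 10

Assumption: (E)-pent-2-en-4-yn-1-ol (6) is taken as commercially available, and the open 5Z-dienone drawn for the target is taken as the stable valence isomer relative to its 2H-pyran (oxa-6π) form, as in the isolated compound.

**Step 1**
Reactants: 1 2,6-dimethoxytoluene
Product: 3 5-bromo-1,3-dimethoxy-2-methylbenzene, via aryl pinacol boronate 2 (not isolated)
Conditions: [Ir(OMe)(cod)]2 (1 mol %), dtbpy (2 mol %), B2pin2, THF, 80 °C; then CuBr2, MeOH–H2O, 80 °C
Reagents that add atoms: bis(pinacolato)diboron CC1(C)OB(OC1(C)C)B1OC(C)(C)C(C)(C)O1 (boron group of intermediate 2 only); copper(II) bromide Br[Cu]Br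
Why: Iridium-catalysed C–H borylation is sterically controlled and should select the only C–H flanked by two hydrogens (para to the methyl group); copper(II) bromide then replaces the boronate by bromine (C–H borylation/halodeboronation).

**Step 2**
Reactants: 3 5-bromo-1,3-dimethoxy-2-methylbenzene
Product: 4 6-bromo-2,4-dimethoxy-3-methylbenzaldehyde
Conditions: Cl2CHOMe, TiCl4, CH2Cl2, 0 °C; aqueous work-up
Reagents that add atoms: dichloromethyl methyl ether COC(Cl)Cl; water O (carbonyl oxygen, on hydrolytic work-up)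
Why: Rieche formylation (electrophilic aromatic substitution) can only occur at the two equivalent free positions, each ortho to one methoxy group and para to the other.

**Step 3**
Reactants: 4 6-bromo-2,4-dimethoxy-3-methylbenzaldehyde
Product: 5 6-bromo-2,4-dihydroxy-3-methylbenzaldehyde
Conditions: BBr3, CH2Cl2, −78 °C to rt; H2O
Reagents that add atoms: none
Why: Lewis-acid cleavage of both aryl methyl ethers with boron tribromide, placed at a stage at which nothing acid-sensitive is present.

**Step 4**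
Reactants: 6 (E)-pent-2-en-4-yn-1-ol
Product: 7 (E)-pent-2-en-4-yn-1-yl acetate
Conditions: Ac2O, pyridine, DMAP (cat.), CH2Cl2, 0 °C
Reagents that add atoms: acetic anhydride CC(=O)OC(C)=O
Why: Standard acetylation of a primary alcohol; the acetate is the ring-A ester of the target and masks the chain terminus of ring B until step 12.

**Step 5**
Reactants: 5 6-bromo-2,4-dihydroxy-3-methylbenzaldehyde; 7 (E)-pent-2-en-4-yn-1-yl acetate
Product: 8 (E)-5-(2-formyl-3,5-dihydroxy-4-methylphenyl)pent-2-en-4-yn-1-yl acetate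
Conditions: PdCl2(PPh3)2 (5 mol %), CuI (10 mol %), Et3N, DMF, 60 °C
Reagents that add atoms: none
Why: Sonogashira coupling; the ortho-formyl group activates the C–Br bond towards oxidative addition, and neither phenol is ortho to the new alkyne, so no benzofuran can form.

**Step 6**
Reactants: 8 (E)-5-(2-formyl-3,5-dihydroxy-4-methylphenyl)pent-2-en-4-yn-1-yl acetate
Product: 10 racemic (E)-3-(7-hydroxy-7-methyl-6,8-dioxo-7,8-dihydro-6H-isochromen-3-yl)allyl acetate, via isochromenylium trifluoroacetate 9 (not isolated)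
Conditions: Au(OAc)3 (5 mol %), TFA, 1,2-dichloroethane, rt; then IBX, Bu4NI (cat.), rt
Reagents that add atoms: IBX (2-iodoxybenzoic acid) O=C1OI(=O)(O)c2ccccc12; trifluoroacetic acid OC(=O)C(F)(F)F (counter-ion of intermediate 9 only)
Why: Gold(III)-catalysed 6-endo-dig cycloisomerisation of the o-alkynylbenzaldehyde gives the 2-benzopyrylium salt, and IBX then delivers oxygen to C7, the carbon ortho to both phenols, in a hydroxylative dearomatisation that creates the C7 stereocentre as a racemate on purpose.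

**Step 7**
Reactants: 11 orsellinic acid (2,4-dihydroxy-6-methylbenzoic acid)
Product: 13 2,4-bis(tert-butyldimethylsilyloxy)-6-methylbenzoic acid, via tris-silyl derivative 12 (not isolated)
Conditions: TBSCl, imidazole, DMF, rt; then AcOH–THF–H2O, rt
Reagents that add atoms: tert-butyldimethylsilyl chloride CC(C)(C)[Si](C)(C)Cl
Why: Exhaustive silylation followed by selective hydrolysis of the labile silyl ester should leave the two aryl silyl ethers, which are carried to the end and leave with fluoride.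

**Step 8**
Reactants: 10 racemic 7-hydroxy pyranoquinone; 13 2,4-bis(tert-butyldimethylsilyloxy)-6-methylbenzoic acid
Product: 15 racemic 3-[(E)-3-acetoxyprop-1-en-1-yl]-7-methyl-6,8-dioxo-7,8-dihydro-6H-isochromen-7-yl 2,4-bis(tert-butyldimethylsilyloxy)-6-methylbenzoate, via acid chloride 14 (not isolated)
Conditions: 1-chloro-N,N,2-trimethylprop-1-en-1-amine, CH2Cl2, rt; then 10, DMAP, Et3N, CH2Cl2, 40 °C
Reagents that add atoms: 1-chloro-N,N,2-trimethylprop-1-en-1-amine (Ghosez reagent) CC(C)=C(Cl)N(C)C (chlorine of intermediate 14 only)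
Why: Neutral acid chloride formation and DMAP-catalysed acylation (nucleophilic catalysis) of the tertiary α-ketol, which is the only free hydroxyl; C7 is not touched.

**Step 9**
Reactants: 15 racemic pyranoquinone ester
Product: 16 racemic 3-[(E)-3-acetoxyprop-1-en-1-yl]-7-methyl-6,8-dioxo-5,6,7,8-tetrahydro-1H-isochromen-7-yl 2,4-bis(tert-butyldimethylsilyloxy)-6-methylbenzoate
Conditions: Hantzsch ester (1.1 equiv), TFA (1 equiv), CH2Cl2, −20 to 0 °C
Reagents that add atoms: none
Why: Protonation on O6 gives a 6-hydroxy-2-benzopyrylium-type cation whose unsubstituted C1 should accept hydride from the Hantzsch ester (transfer hydrogenation of a pyrylium salt); tautomerisation of the resulting dienol gives the C5-methylene dione.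

**Step 10**
Reactants: 16 racemic C5-methylene dione ester
Product: 17 (S)-3-[(E)-3-acetoxyprop-1-en-1-yl]-7-methyl-6,8-dioxo-5,6,7,8-tetrahydro-1H-isochromen-7-yl 2,4-bis(tert-butyldimethylsilyloxy)-6-methylbenzoate (the unreacted enantiomer, recovered) and 18 (6R,7R)-3-[(E)-3-acetoxyprop-1-en-1-yl]-6-hydroxy-7-methyl-8-oxo-5,6,7,8-tetrahydro-1H-isochromen-7-yl 2,4-bis(tert-butyldimethylsilyloxy)-6-methylbenzoate
Conditions: RuCl[(R,R)-TsDPEN](p-cymene) (2 mol %), HCO2H–Et3N (5:2), CH2Cl2, 0 °C, stopped near 50 % conversion; chromatographic separation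
Reagents that add atoms: none
Why: Noyori–Ikariya outer-sphere transfer of Ru–H and N–H to the C6 keto tautomer; the closest precedents are the transfer-hydrogenative desymmetrisation of 2,2-disubstituted cyclic 1,3-diones and kinetic resolutions of α-quaternary ketones with the same catalysts. No ring is closed and only C6 is created. In the dione the 7-aroyloxy group should sit axial (methyl equatorial, dipole minimisation), so hydride prefers the face anti to it (Felkin–Anh, axial attack) and gives the cis 6-hydroxy-7-acyloxy array; the (R,R)-catalyst, expected by the aryl-ketone model (acyl-bearing C7 as the large π-group) to form the 6R carbinol, finds that face matched only in (R)-16, which should go to (6R,7R)-18, while (S)-16 = 17 is mismatched and should remain. The step needs a high selectivity factor (secured by catalyst and substrate preference coinciding in one enantiomer only), C6 over C8 (C8=O is a vinylogous ester carbonyl, O2–C3=C4–C4a=C8a–C8=O, between two fully substituted carbons) and interruption near half conversion. Should the sense of induction prove opposite, the (S,S)-complex is used with the same logic.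

**Step 11**
Reactants: 18 (6R,7R)-6-hydroxy 7-aroyl ester
Product: 19 (6R,7R)-3-[(E)-3-acetoxyprop-1-en-1-yl]-7-hydroxy-7-methyl-8-oxo-5,6,7,8-tetrahydro-1H-isochromen-6-yl 2,4-bis(tert-butyldimethylsilyloxy)-6-methylbenzoate
Conditions: DBU (0.2 equiv), THF, 0 °C to rt
Reagents that add atoms: none
Why: Base-catalysed 1,2-O→O acyl migration through the cis-fused five-membered orthoacid, possible only because O6 and O7 are cis, should run downhill to the less congested secondary ester with the freed tertiary hydroxyl hydrogen-bonded to C8=O; no stereocentre is touched.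

**Step 12**
Reactants: 19 (6R,7R)-6-aroyl ester acetate
Product: 20 (6R,7R)-7-hydroxy-3-[(E)-3-hydroxyprop-1-en-1-yl]-7-methyl-8-oxo-5,6,7,8-tetrahydro-1H-isochromen-6-yl 2,4-bis(tert-butyldimethylsilyloxy)-6-methylbenzoate
Conditions: immobilised Candida antarctica lipase B, n-BuOH, MTBE, 30 °C
Reagents that add atoms: none
Why: Lipase-catalysed transesterification should cleave the unhindered primary acetate under neutral conditions and leave the hindered aroyl ester and the aryl silyl ethers alone.

**Step 13**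
Reactants: 20 allylic alcohol
Product: 21 (6R,7R)-7-hydroxy-7-methyl-8-oxo-3-[(E)-3-oxoprop-1-en-1-yl]-5,6,7,8-tetrahydro-1H-isochromen-6-yl 2,4-bis(tert-butyldimethylsilyloxy)-6-methylbenzoate
Conditions: activated MnO2, CH2Cl2, rt
Reagents that add atoms: none
Why: Manganese dioxide oxidises only the primary allylic alcohol; the remaining hydroxyl is tertiary.

**Step 14**
Reactants: 17 (S)-dione ester; 21 ring-B enal
Product: 22 tetrakis(tert-butyldimethylsilyl) ether of the target (5Z triene, 7S, 6′R,7′R)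
Conditions: ethylenediammonium diacetate (20 mol %), 4 Å molecular sieves, CH2Cl2, rt
Reagents that add atoms: none
Why: Knoevenagel condensation via the iminium ion of the enal: C5 of 17, between C6=O and the C4a=C8a–C8=O enone, is the only acidic methylene, and the reversible amine-catalysed condensation should settle on the thermodynamic 5Z geometry (chain syn to C6=O, away from C4–H) with the E bond of the enal retained.

**Step 15**
Reactants: 22 tetrasilyl ether
Product: 23 CNP0283591.2 (target)
Conditions: HF·pyridine, pyridine, THF, 0 °C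
Reagents that add atoms: none
Why: Buffered fluoride should cleave the four aryl silyl ethers without touching the allylic acetate, the two aroyl esters or the enol ethers.

**Compound list**

1 | 2,6-dimethoxytoluene | COc1cccc(OC)c1C | starting material
2 | 2-(3,5-dimethoxy-4-methylphenyl)-4,4,5,5-tetramethyl-1,3,2-dioxaborolane | COc1cc(B2OC(C)(C)C(C)(C)O2)cc(OC)c1C | intermediate
3 | 5-bromo-1,3-dimethoxy-2-methylbenzene | COc1cc(Br)cc(OC)c1C | intermediate
4 | 6-bromo-2,4-dimethoxy-3-methylbenzaldehyde | COc1cc(Br)c(C=O)c(OC)c1C | intermediate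
5 | 6-bromo-2,4-dihydroxy-3-methylbenzaldehyde | Cc1c(O)cc(Br)c(C=O)c1O | intermediate
6 | (E)-pent-2-en-4-yn-1-ol | OC/C=C/C#C | starting material
7 | (E)-pent-2-en-4-yn-1-yl acetate | CC(=O)OC/C=C/C#C | intermediate
8 | (E)-5-(2-formyl-3,5-dihydroxy-4-methylphenyl)pent-2-en-4-yn-1-yl acetate | CC(=O)OC/C=C/C#Cc1cc(O)c(C)c(O)c1C=O | intermediate
9 | 3-[(E)-3-acetoxyprop-1-en-1-yl]-6,8-dihydroxy-7-methylisochromenylium trifluoroacetate | CC(=O)OC/C=C/c1cc2cc(O)c(C)c(O)c2c[o+]1.[O-]C(=O)C(F)(F)F | intermediate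
10 | racemic (E)-3-(7-hydroxy-7-methyl-6,8-dioxo-7,8-dihydro-6H-isochromen-3-yl)allyl acetate | CC(=O)OC/C=C/C1=CC2=CC(=O)C(C)(O)C(=O)C2=CO1 | intermediate
11 | orsellinic acid | Cc1cc(O)cc(O)c1C(=O)O | starting material
12 | tert-butyldimethylsilyl 2,4-bis(tert-butyldimethylsilyloxy)-6-methylbenzoate | Cc1cc(O[Si](C)(C)C(C)(C)C)cc(O[Si](C)(C)C(C)(C)C)c1C(=O)O[Si](C)(C)C(C)(C)C | intermediate
13 | 2,4-bis(tert-butyldimethylsilyloxy)-6-methylbenzoic acid | Cc1cc(O[Si](C)(C)C(C)(C)C)cc(O[Si](C)(C)C(C)(C)C)c1C(=O)O | intermediate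
14 | 2,4-bis(tert-butyldimethylsilyloxy)-6-methylbenzoyl chloride | Cc1cc(O[Si](C)(C)C(C)(C)C)cc(O[Si](C)(C)C(C)(C)C)c1C(Cl)=O | intermediate
15 | racemic 3-[(E)-3-acetoxyprop-1-en-1-yl]-7-methyl-6,8-dioxo-7,8-dihydro-6H-isochromen-7-yl 2,4-bis(tert-butyldimethylsilyloxy)-6-methylbenzoate | CC(=O)OC/C=C/C1=CC2=CC(=O)C(C)(OC(=O)c3c(C)cc(O[Si](C)(C)C(C)(C)C)cc3O[Si](C)(C)C(C)(C)C)C(=O)C2=CO1 | intermediate
16 | racemic 3-[(E)-3-acetoxyprop-1-en-1-yl]-7-methyl-6,8-dioxo-5,6,7,8-tetrahydro-1H-isochromen-7-yl 2,4-bis(tert-butyldimethylsilyloxy)-6-methylbenzoate | CC(=O)OC/C=C/C1=CC2=C(CO1)C(=O)C(C)(OC(=O)c1c(C)cc(O[Si](C)(C)C(C)(C)C)cc1O[Si](C)(C)C(C)(C)C)C(=O)C2 | intermediate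
17 | (S)-enantiomer of 16 | CC(=O)OC/C=C/C1=CC2=C(CO1)C(=O)[C@@](C)(OC(=O)c1c(C)cc(O[Si](C)(C)C(C)(C)C)cc1O[Si](C)(C)C(C)(C)C)C(=O)C2 | intermediate
18 | (6R,7R)-3-[(E)-3-acetoxyprop-1-en-1-yl]-6-hydroxy-7-methyl-8-oxo-5,6,7,8-tetrahydro-1H-isochromen-7-yl 2,4-bis(tert-butyldimethylsilyloxy)-6-methylbenzoate | CC(=O)OC/C=C/C1=CC2=C(CO1)C(=O)[C@](C)(OC(=O)c1c(C)cc(O[Si](C)(C)C(C)(C)C)cc1O[Si](C)(C)C(C)(C)C)[C@H](O)C2 | intermediate
19 | (6R,7R)-3-[(E)-3-acetoxyprop-1-en-1-yl]-7-hydroxy-7-methyl-8-oxo-5,6,7,8-tetrahydro-1H-isochromen-6-yl 2,4-bis(tert-butyldimethylsilyloxy)-6-methylbenzoate | CC(=O)OC/C=C/C1=CC2=C(CO1)C(=O)[C@](C)(O)[C@H](OC(=O)c1c(C)cc(O[Si](C)(C)C(C)(C)C)cc1O[Si](C)(C)C(C)(C)C)C2 | intermediate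
20 | (6R,7R)-7-hydroxy-3-[(E)-3-hydroxyprop-1-en-1-yl]-7-methyl-8-oxo-5,6,7,8-tetrahydro-1H-isochromen-6-yl 2,4-bis(tert-butyldimethylsilyloxy)-6-methylbenzoate | OC/C=C/C1=CC2=C(CO1)C(=O)[C@](C)(O)[C@H](OC(=O)c1c(C)cc(O[Si](C)(C)C(C)(C)C)cc1O[Si](C)(C)C(C)(C)C)C2 | intermediate
21 | (6R,7R)-7-hydroxy-7-methyl-8-oxo-3-[(E)-3-oxoprop-1-en-1-yl]-5,6,7,8-tetrahydro-1H-isochromen-6-yl 2,4-bis(tert-butyldimethylsilyloxy)-6-methylbenzoate | O=C/C=C/C1=CC2=C(CO1)C(=O)[C@](C)(O)[C@H](OC(=O)c1c(C)cc(O[Si](C)(C)C(C)(C)C)cc1O[Si](C)(C)C(C)(C)C)C2 | intermediate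
22 | tetrakis(tert-butyldimethylsilyl) ether of the target | CC(=O)OC/C=C/C1=CC2=C(CO1)C(=O)[C@@](C)(OC(=O)c1c(C)cc(O[Si](C)(C)C(C)(C)C)cc1O[Si](C)(C)C(C)(C)C)C(=O)/C2=C\C=C\C1=CC2=C(CO1)C(=O)[C@](C)(O)[C@H](OC(=O)c1c(C)cc(O[Si](C)(C)C(C)(C)C)cc1O[Si](C)(C)C(C)(C)C)C2 | intermediate
23 | CNP0283591.2 | CC(=O)OC/C=C/C1=CC2=C(CO1)C(=O)[C@@](C)(OC(=O)c1c(C)cc(O)cc1O)C(=O)/C2=C\C=C\C1=CC2=C(CO1)C(=O)[C@](C)(O)[C@H](OC(=O)c1c(C)cc(O)cc1O)C2 | target

**Step count.** Total: 15 steps. Longest linear sequence: 13 steps (1, 2, 3, 5, 6, 8, 9, 10, 11, 12, 13, 14, 15).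

**Steps most likely to fail**

Step 10. The resolution may show a low selectivity factor: the mismatched enantiomer is reduced at a comparable rate, or catalyst control overrides the substrate bias and trans alcohol forms, so that neither half is obtained enantiopure. Fallback: set out from racemic 16 and separate the enantiomers by preparative chromatography on a chiral stationary phase into 17 and the (R)-enantiomer F1. Reduce F1 with NaBH4/CeCl3 in MeOH–THF at −78 °C under substrate control alone (hydride anti to the axial aroyloxy group), which comes back to the route at 18; 17 enters step 14 unchanged.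

Step 8. The hindered tertiary α-ketol may not be acylated by the di-ortho-substituted aroyl chloride, or the amine catalyst may add to C1 of the pyranoquinone. Fallback: set out from 8 and 14 and let the aroyl group arrive on O7 by an intramolecular shift instead of an intermolecular acylation. Acylate the more acidic, non-chelated 4-hydroxyl of 8 (Et3N, CH2Cl2, 0 °C) to the aryl ester F2. Cycloisomerise it as in step 6 to the 6-aroyloxy-8-hydroxyisochromenylium salt F3. IBX hydroxylation ortho to the free 8-hydroxyl then gives the O6-acylated 7-hydroxy-8-oxo pyrylium F4, an activated acyl donor whose aroyl group should shift to the adjacent C7 hydroxyl through a five-membered orthoester. This comes back to the route at 15.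

Step 9. Hydride may be delivered to C3 or to a carbonyl group instead of C1, or the enol ether of 16 may be reduced further under acid. Fallback: move the hydride transfer to the isochromenylium stage, where reduction at C1 is standard. Set out from 8, form 9 as in step 6 and add the Hantzsch ester to reach the 1H-isochromene-6,8-diol F5. Dearomatise F5 at C7 with IBX to the racemic 7-hydroxy dione F6. Acylate F6 with 14 (DMAP, Et3N), if necessary through the O6 enol ester and its 1,2-shift to O7, which comes back to the route at 16.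

**Further compounds**

F1 | step 10 | (R)-enantiomer of 16 | CC(=O)OC/C=C/C1=CC2=C(CO1)C(=O)[C@](C)(OC(=O)c1c(C)cc(O[Si](C)(C)C(C)(C)C)cc1O[Si](C)(C)C(C)(C)C)C(=O)C2
F2 | step 8 | 5-[(E)-5-acetoxypent-3-en-1-yn-1-yl]-4-formyl-3-hydroxy-2-methylphenyl 2,4-bis(tert-butyldimethylsilyloxy)-6-methylbenzoate | CC(=O)OC/C=C/C#Cc1cc(OC(=O)c2c(C)cc(O[Si](C)(C)C(C)(C)C)cc2O[Si](C)(C)C(C)(C)C)c(C)c(O)c1C=O
F3 | step 8 | 3-[(E)-3-acetoxyprop-1-en-1-yl]-6-aroyloxy-8-hydroxy-7-methylisochromenylium trifluoroacetate (aroyl = 2,4-bis(tert-butyldimethylsilyloxy)-6-methylbenzoyl) | CC(=O)OC/C=C/c1cc2cc(OC(=O)c3c(C)cc(O[Si](C)(C)C(C)(C)C)cc3O[Si](C)(C)C(C)(C)C)c(C)c(O)c2c[o+]1.[O-]C(=O)C(F)(F)F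
F4 | step 8 | racemic 3-[(E)-3-acetoxyprop-1-en-1-yl]-6-aroyloxy-7-hydroxy-7-methyl-8-oxo-7,8-dihydroisochromenylium trifluoroacetate | CC(=O)OC/C=C/c1cc2C=C(OC(=O)c3c(C)cc(O[Si](C)(C)C(C)(C)C)cc3O[Si](C)(C)C(C)(C)C)C(C)(O)C(=O)c2c[o+]1.[O-]C(=O)C(F)(F)F
F5 | step 9 | (E)-3-(6,8-dihydroxy-7-methyl-1H-isochromen-3-yl)allyl acetate | CC(=O)OC/C=C/C1=Cc2cc(O)c(C)c(O)c2CO1
F6 | step 9 | racemic (E)-3-(7-hydroxy-7-methyl-6,8-dioxo-5,6,7,8-tetrahydro-1H-isochromen-3-yl)allyl acetate | CC(=O)OC/C=C/C1=CC2=C(CO1)C(=O)C(C)(O)C(=O)C2
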